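## Retrosynthetic overview
- The C13 carbinol and vinyl group come from the methyl ketone: catalyst-controlled CH2 transfer gives the oxirane, and a one-carbon homologation opens it.
- The saturated ketone comes from the ring-conjugated dienone by 1,4-reduction.
- The dienone comes from an acyclic 2,5-dialkylfuran diene in one cascade. Ring A closes first, then ring B. Ring B closes on the substituted furan carbon, so the furan loses its aromaticity and opens to the enone and the tetrasubstituted alkene. C–Hg is then exchanged for C–Br.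
- The furan diene comes from 2-methylfuran (which supplies C9, C11, C12, C13, C16 and the oxygen) and (E)-geranylacetone (the other 13 carbons).

Assumption: geranylacetone is used as the pure 5E isomer, and for each chiral ligand the antipode that gives the drawn configuration is taken.

## Route

**Step 1**
Reactants: 1 2-methylfuran; 2 (5E)-6,10-dimethylundeca-5,9-dien-2-one ((E)-geranylacetone)
Product: 4 (±)-(5E)-6,10-dimethyl-2-(5-methylfuran-2-yl)undeca-5,9-dien-2-ol, via 5-methyl-2-furyllithium 3 (not isolated)
Conditions: n-BuLi, THF, 0 °C; 2, −78 → 0 °C; H2O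
Reagents that add atoms: none
Why: Lithiation of 2-methylfuran is specific for the free C5 position and the furyllithium adds 1,2 to the methyl ketone (organolithium carbonyl addition); the carbinol centre is racemic and is removed in step 2.

**Step 2**
Reactants: 4
Product: 5 (±)-2-[(5E)-6,10-dimethylundeca-5,9-dien-2-yl]-5-methylfuran
Conditions: Et3SiH, TFA, CH2Cl2, −78 °C
Reagents that add atoms: none
Why: Ionic hydrogenation (SN1 deoxygenation): the tertiary furfuryl alcohol ionises at −78 °C much faster than the trisubstituted alkenes are protonated, and the silane delivers hydride to the exocyclic carbon so the furan is regained; the methine centre is racemic and is erased in step 3.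

**Step 3 (key step)**
Reactants: 5
Product: 8 (3E)-4-[(4aS,6R,8aR)-6-bromo-2,5,5,8a-tetramethyl-3,4,4a,5,6,7,8,8a-octahydronaphthalen-1-yl]but-3-en-2-one, via spiro-2H-furanium mercurial 6 (not isolated), via alkylmercury bromide dienone 7 (not isolated)
Conditions: Hg(OTf)2, C2-symmetric bis(oxazoline) L*, 2,6-di-tert-butyl-4-methylpyridine, CH2Cl2, −78 → 0 °C; LiBr, THF; Br2, pyridine, 0 °C
Reagents that add atoms: bromine, BrBr
Why: Proposed new method: the ligated Hg(II) π-acid engages only the terminal trisubstituted alkene (mercury-triflate olefin cyclisation, a type that tolerates furans where Br+ donors would not) and the ligand selects the alkene face (ligand-controlled mercuriocyclisation); the chair–chair antiperiplanar cascade of the E-alkene closes ring A and then ring B, fixing equatorial C6–Hg and 4a-H trans to 8a-CH3 in one event; the C8a cation is caught by the alkyl-bearing furan C2 because that gives the six-membered ring (C3 would give a seven-membered one) and is the most nucleophilic site (ipso-Friedel–Crafts dearomatisation, furan-terminated cation–olefin cyclisation); ion 6 cannot rearomatise by proton loss, so it breaks its C–O bond and loses the only adjacent proton (the former methine H, so both epimers of 5 converge) to give the tetrasubstituted alkene and the enone (acid-type furan ring opening); Br2 in pyridine then replaces Hg by Br with retention (SE2 bromodemercuration) while the Z-enone equilibrates to E.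

**Step 4**
Reactants: 8
Product: 10 4-[(4aS,6R,8aR)-6-bromo-2,5,5,8a-tetramethyl-3,4,4a,5,6,7,8,8a-octahydronaphthalen-1-yl]butan-2-one, via triethylsilyl enol ether 9 (not isolated)
Conditions: Et3SiH, RhCl(PPh3)3 (1 mol %), PhMe, 50 °C; 1 M HCl, THF
Reagents that add atoms: none
Why: Rh-catalysed 1,4-hydrosilylation of the enone (the β-ionone to dihydro-β-ionone reaction type) leaves the hindered tetrasubstituted alkene and the secondary bromide untouched, and hydrolysis of 9 gives the ketone; no stereocentre is formed.

**Step 5**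
Reactants: 10
Product: 11 (2R)-2-{2-[(4aS,6R,8aR)-6-bromo-2,5,5,8a-tetramethyl-3,4,4a,5,6,7,8,8a-octahydronaphthalen-1-yl]ethyl}-2-methyloxirane
Conditions: Me3S(O)I, NaH, THF; La–Li3–tris(binaphthoxide) (5 mol %), (2,4,6-(MeO)3C6H2)3P=O (5 mol %), MS 5 Å, rt
Reagents that add atoms: trimethylsulfoxonium iodide, C[S+](C)(C)=O.[I-]
Why: Catalytic asymmetric Corey–Chaykovsky epoxidation of a methyl ketone: the La/Li binaphthoxide–phosphine oxide catalyst distinguishes CH3 from CH2CH2R and delivers CH2 to one carbonyl face, so C13 (R) is set by the catalyst independently of the remote decalin.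

**Step 6**
Reactants: 11
Product: 13 (3R)-5-[(4aS,6R,8aR)-6-bromo-2,5,5,8a-tetramethyl-3,4,4a,5,6,7,8,8a-octahydronaphthalen-1-yl]-3-methylpent-1-en-3-ol (target), via oxido-sulfonium betaine 12 (not isolated)
Conditions: Me3SI (4 equiv), n-BuLi (3.9 equiv), THF, −10 °C → rt
Reagents that add atoms: trimethylsulfonium iodide, C[S+](C)C.[I-]
Why: One-carbon homologation of an epoxide to an allylic alcohol with excess dimethylsulfonium methylide: SN2 opening at the oxirane CH2 gives 12, which loses Me2S by β-elimination to form the vinyl group; the C13–O bond is never broken, so (R) is retained, and the equatorial bromide has no antiperiplanar H for E2.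

## Compound list
1 | 2-methylfuran | Cc1ccco1 | starting material
2 | (E)-geranylacetone | CC(=O)CC/C=C(\C)CCC=C(C)C | starting material
3 | 5-methyl-2-furyllithium | [Li]c1ccc(C)o1 | intermediate
4 | (±)-(5E)-6,10-dimethyl-2-(5-methylfuran-2-yl)undeca-5,9-dien-2-ol | Cc1ccc(o1)C(C)(O)CC/C=C(\C)CCC=C(C)C | intermediate
5 | (±)-2-[(5E)-6,10-dimethylundeca-5,9-dien-2-yl]-5-methylfuran | Cc1ccc(o1)C(C)CC/C=C(\C)CCC=C(C)C | intermediate
6 | (4aS,6R,8aR)-6-(triflyloxymercurio)-2,5,5,8a,5'-pentamethyl-octahydrospiro[naphthalene-1,2'-furan]-1'-ium triflate (epimers at C1/C2) | CC1CC[C@@H]2C(C)(C)[C@H]([Hg]OS(=O)(=O)C(F)(F)F)CC[C@@]2(C)C13C=CC(C)=[O+]3.[O-]S(=O)(=O)C(F)(F)F | intermediate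
7 | (3Z)-4-[(4aS,6R,8aR)-6-(bromomercurio)-2,5,5,8a-tetramethyl-octahydronaphthalen-1-yl]but-3-en-2-one | CC(=O)/C=C\C1=C(C)CC[C@@H]2C(C)(C)[C@H]([Hg]Br)CC[C@@]12C | intermediate
8 | (3E)-4-[(4aS,6R,8aR)-6-bromo-2,5,5,8a-tetramethyl-octahydronaphthalen-1-yl]but-3-en-2-one | CC(=O)/C=C/C1=C(C)CC[C@@H]2C(C)(C)[C@H](Br)CC[C@@]12C | intermediate
9 | triethylsilyl enol ether of 10 | CC(O[Si](CC)(CC)CC)=CCC1=C(C)CC[C@@H]2C(C)(C)[C@H](Br)CC[C@@]12C | intermediate
10 | 4-[(4aS,6R,8aR)-6-bromo-2,5,5,8a-tetramethyl-octahydronaphthalen-1-yl]butan-2-one | CC(=O)CCC1=C(C)CC[C@@H]2C(C)(C)[C@H](Br)CC[C@@]12C | intermediate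
11 | (2R)-2-methyl-2-[2-(bromodecalinyl)ethyl]oxirane | C1[C@](C)(O1)CCC2=C(C)CC[C@@H]3C(C)(C)[C@H](Br)CC[C@@]23C | intermediate
12 | (3R)-3-oxido-3-methyl-5-(bromodecalinyl)pentyl dimethylsulfonium betaine | C[S+](C)CC[C@](C)([O-])CCC1=C(C)CC[C@@H]2C(C)(C)[C@H](Br)CC[C@@]12C | intermediate
13 | (3R)-5-[(4aS,6R,8aR)-6-bromo-2,5,5,8a-tetramethyl-octahydronaphthalen-1-yl]-3-methylpent-1-en-3-ol | C=C[C@](C)(O)CCC1=C(C)CC[C@@H]2C(C)(C)[C@H](Br)CC[C@@]12C | target

## Step count and risks
Total steps: 6. Longest linear sequence: 6.

**Step 3 is the most likely to fail.**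
- The C8a cation may eliminate before the furan captures it.
- The ipso adduct may revert, or may lose a proton from its methyl group instead of opening.
- The epimer of 5 that places its methyl group axial may stop at the monocycle.

The fallback sets out from 2 and comes back at 10, and it gives up the furan terminator. Vinylmagnesium bromide adds to 2 to give (E)-nerolidol F1. 2-Methoxypropene with catalytic acid at 120 °C (Saucy–Marbet Claisen) converts it into farnesylacetone F2. With no furan present, a direct asymmetric bromocyclisation (DBDMH, chiral thiophosphoramide Lewis base) can be used. The ketone oxygen caps the C8 cation and gives the tricyclic bromo enol ether F3. TsOH in toluene then isomerises this to the tetrasubstituted-alkene ketone 10.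

**Step 5 is second.** Catalyst control at a dialkyl ketone may give an insufficient C13 ratio. The fallback sets out from 10 and comes back at 13.
- Horner–Wadsworth–Emmons reaction with triethyl phosphonoacetate gives the (E)-enoate F4.
- DIBAL-H reduces it to the allylic alcohol F5.
- Sharpless epoxidation with D-(−)-diisopropyl tartrate gives the (2R,3R)-epoxy alcohol F6.
- I2/PPh3/imidazole converts this to the epoxy iodide F7.
- Zinc in ethanol opens F7 reductively to the tertiary vinyl carbinol 13, with the C13–O bond intact.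

**Step 2 is third.** Acid may cyclise or isomerise the diene, or the furfuryl cation may oligomerise. The fallback sets out from 2 (and uses 3) and comes back at 5 without any cation. NaBH4 reduces 2 to the secondary alcohol F8. I2/PPh3/imidazole gives the secondary iodide F9. ZnCl2 transmetalates 3 to (5-methylfuran-2-yl)zinc chloride F10. A nickel-catalysed Negishi coupling of F9 with F10 then gives 5.

## Further compounds
F1 | step 3 | (E)-nerolidol | C=CC(C)(O)CC/C=C(\C)CCC=C(C)C
F2 | step 3 | farnesylacetone (9E; 5E/5Z) | CC(=O)CCC=C(C)CC/C=C(\C)CCC=C(C)C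
F3 | step 3 | tricyclic bromo enol ether (8,13-epoxide, A/B as in 10) | CC1=CCC2C(C)(O1)CC[C@@H]3C(C)(C)[C@H](Br)CC[C@@]23C
F4 | step 5 | ethyl (E)-enoate from 10 | CCOC(=O)/C=C(\C)CCC1=C(C)CC[C@@H]2C(C)(C)[C@H](Br)CC[C@@]12C
F5 | step 5 | (E)-allylic alcohol | OC/C=C(\C)CCC1=C(C)CC[C@@H]2C(C)(C)[C@H](Br)CC[C@@]12C
F6 | step 5 | (2R,3R)-epoxy alcohol | OC[C@H]1O[C@]1(C)CCC2=C(C)CC[C@@H]3C(C)(C)[C@H](Br)CC[C@@]23C
F7 | step 5 | epoxy iodide | IC[C@H]1O[C@]1(C)CCC2=C(C)CC[C@@H]3C(C)(C)[C@H](Br)CC[C@@]23C
F8 | step 2 | (5E)-6,10-dimethylundeca-5,9-dien-2-ol | CC(O)CC/C=C(\C)CCC=C(C)C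
F9 | step 2 | (5E)-10-iodo-2,6-dimethylundeca-2,6-diene | CC(I)CC/C=C(\C)CCC=C(C)C
F10 | step 2 | (5-methylfuran-2-yl)zinc chloride | Cc1ccc([Zn]Cl)o1
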